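**Retrosynthetic overview**

1. The strategy rests on the two-carbon bridge C7(=O)–C8(OH)(CH3) of the bicyclo[2.2.2]oct-2-ene (bridgeheads C1–CH3 and C4–H). This alpha-ketol is what a 1,2-shift of C4 from C7 to an acetyl carbon leaves behind, so the C4–C8 bond is disconnected back to a 7-acetyl-7-hydroxynorbornene.
2. After the shift, three bonds remain to be made or broken: the C3–acyl bond (hex-4-enoyl, C-acylation of the C2 ketone), the C6–CO bond of the sorbyl ketone (thioester, Pd/Cu coupling with a dienylboronic acid) and the tetronate O–CH3 bond (LiCl).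
3. Before the shift, the acetyl group comes from a C7 ethynyl group (hydration), the tetronate ring is built on the C5 acetyl group, and the norbornene comes from a Diels–Alder reaction of a 5-hydroxy-5-alkynyl-2-methoxy-1-methylcyclopentadiene with tert-butyl (E)-4-oxopent-2-enoate.
4. The diene is made from (S)-4-silyloxycyclopent-2-enone. Its carbinol carbon is the only stereocentre taken from the chiral pool and directs all the others.
5. Ring order: cyclopentadiene, norbornene (Diels–Alder), butenolide (tetronate), bicyclo[2.2.2]octene (ketol shift).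

Key step: step 13

Remark: the 2-hydroxy-3-acyl enol drawn in the target is treated as one tautomer of the C2/C3 beta-diketone. Atom numbers used below: C1 methyl bridgehead, C2 oxygen-bearing alkene carbon, C3, C4 CH bridgehead, C5, C6, C7 one-carbon bridge (norbornenes), or C7 bridge ketone on C1 and C8 carbinol carbon on C4 (bicyclooctenes). Absolute configurations of the bicyclic compounds are those of the SMILES.

**Route**

Step 1
Reactants: 1 (S)-4-[(tert-butyldimethylsilyl)oxy]cyclopent-2-en-1-one; 2 ethynyltri(propan-2-yl)silane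
Product: 3 (1R,4S)-4-[(tert-butyldimethylsilyl)oxy]-1-[(triisopropylsilyl)ethynyl]cyclopent-2-en-1-ol
Conditions: 2, n-BuLi, THF, −78 °C; then 1, −78 °C; NH4Cl aq.; chromatography
Reagents that add atoms: none
Why: 1,2-addition of a lithium acetylide to the enone carbonyl; the nucleophile should enter anti to the C4 silyloxy group, which sets the carbinol carbon (R) with OH cis to OTBS, and the minor epimer is removed by chromatography.

Step 2
Reactants: 3 (1R,4S)-4-[(tert-butyldimethylsilyl)oxy]-1-[(triisopropylsilyl)ethynyl]cyclopent-2-en-1-ol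
Product: 4 (1R,4S)-1-[(triisopropylsilyl)ethynyl]cyclopent-2-ene-1,4-diol
Conditions: HF·pyridine, pyridine, THF, 0 °C to rt
Reagents that add atoms: none
Why: acidic fluoride cleaves the secondary O–Si bond, while the alkynyl–Si(iPr)3 bond and the tertiary allylic alcohol should be left alone in the pyridine-buffered medium.

Step 3
Reactants: 4 (1R,4S)-1-[(triisopropylsilyl)ethynyl]cyclopent-2-ene-1,4-diol
Product: 5 (R)-4-hydroxy-4-[(triisopropylsilyl)ethynyl]cyclopent-2-en-1-one
Conditions: MnO2, CH2Cl2, rt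
Reagents that add atoms: none
Why: MnO2 oxidises the secondary allylic alcohol selectively, so the tertiary carbinol is kept and becomes the only stereocentre.

Step 4
Reactants: 5 (R)-4-hydroxy-4-[(triisopropylsilyl)ethynyl]cyclopent-2-en-1-one
Product: 6 (4S)-5-methyl-4-[(triisopropylsilyl)ethynyl]-4-[(trimethylsilyl)oxy]cyclopent-2-en-1-one (both C5 epimers)
Conditions: LiN(SiMe3)2 (2.1 equiv), THF, −78 °C; MeI, −78 to −40 °C; then Me3SiCl, −40 to 0 °C
Reagents that add atoms: iodomethane, CI; chlorotrimethylsilane, C[Si](C)(C)Cl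
Why: enolate alkylation of the alkoxide–enolate dianion, which can react only at C5 (the one enolisable position) and cannot lose oxide by beta-elimination, followed by capping of the lithium alkoxide; the new C5 centre is not controlled and is destroyed in step 5.

Step 5
Reactants: 6 (4S)-5-methyl-4-[(triisopropylsilyl)ethynyl]-4-[(trimethylsilyl)oxy]cyclopent-2-en-1-one
Product: 8 (S)-3-methoxy-2-methyl-1-[(triisopropylsilyl)ethynyl]cyclopenta-2,4-dien-1-ol, via O-trimethylsilyl methoxydiene 7 (not isolated)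
Conditions: KN(SiMe3)2, THF–DMPU, −78 °C; Me2SO4, −78 to −30 °C; then K2CO3, MeOH, 0 °C; cold NaHCO3 work-up, used at once
Reagents that add atoms: dimethyl sulfate, COS(=O)(=O)OC
Why: O-alkylation of a potassium enolate by a hard electrophile in a dipolar medium, favoured because C5 is flanked by a methyl group and a quaternary carbon and kept cold so that the beta-silyloxy enolate does not eliminate; methanolic carbonate then frees the tertiary hydroxyl, and no stereocentre is touched.

Step 6
Reactants: 9 (E)-4-oxopent-2-enoic acid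
Product: 10 tert-butyl (E)-4-oxopent-2-enoate
Conditions: tert-butyl 2,2,2-trichloroacetimidate, cyclohexane/CH2Cl2, rt
Reagents that add atoms: tert-butyl 2,2,2-trichloroacetimidate, CC(C)(C)OC(=N)C(Cl)(Cl)Cl
Why: esterification of a carboxylic acid by a tert-butyl trichloroacetimidate (the acid protonates the imidate); the E alkene and the ketone are untouched.

Step 7
Reactants: 8 (S)-3-methoxy-2-methyl-1-[(triisopropylsilyl)ethynyl]cyclopenta-2,4-dien-1-ol; 10 tert-butyl (E)-4-oxopent-2-enoate
Product: 11 tert-butyl 5-endo-acetyl-7-hydroxy-2-methoxy-1-methyl-7-[(triisopropylsilyl)ethynyl]bicyclo[2.2.1]hept-2-ene-6-exo-carboxylate (C7 hydroxyl on the C5–C6 side)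
Conditions: toluene, −20 °C to rt
Reagents that add atoms: none
Why: Diels–Alder reaction with normal electron demand, in which the C2 methoxy group makes C1 the nucleophilic terminus and the ketone makes the ester-bearing carbon the electrophilic one (ester carbon to C1, acetyl carbon to C4); the dienophile should add to the diene face that carries OH (the known preference of 5-oxygenated cyclopentadienes, helped by an O–H···O=C hydrogen bond) with the acetyl group endo by the Alder rule and the bulky ester exo beside the small hydroxyl, which sets C1, C4, C5 and C6 from C7.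

Step 8
Reactants: 11 Diels–Alder adduct (norbornene keto ester); 12 methyl propiolate
Product: 13 norbornene carrying at C5 the (S)-tertiary carbinol C(CH3)(OH)–C≡C–CO2CH3
Conditions: 12 (3 equiv), LiN(SiMe3)2 (3 equiv), THF, −78 °C; then 11, −78 °C; NH4Cl aq.
Reagents that add atoms: none
Why: acetylide addition to the methyl ketone (the tert-butyl ester is inert and the C7 hydroxyl only consumes base); by the Felkin–Anh model the bridgehead C4, with the C2=C3 bridge folded under the endo face, is the large group and the nucleophile enters anti to it past the C5 hydrogen, which should give the S carbinol needed for the tetronate.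

Step 9
Reactants: 13 tertiary propargylic alcohol (ynoate)
Product: 14 norbornene carrying at C5 the (2S)-3-methoxy-2-methyl-5-oxo-2,5-dihydrofuran-2-yl group
Conditions: NaOMe, MeOH, 0 °C to rt
Reagents that add atoms: methanol, CO
Why: conjugate addition of methoxide to the ynoate and lactonisation of the tertiary hydroxyl onto the methyl ester (the classical route from 4-hydroxyalk-2-ynoates to methyl tetronates); the tert-butyl ester and the silylalkyne resist methoxide and the carbinol configuration is kept.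

Step 10
Reactants: 14 methyl tetronate lacking the ring methyl group
Product: 15 norbornene carrying at C5 the (2S)-3-methoxy-2,4-dimethyl-5-oxo-2,5-dihydrofuran-2-yl group
Conditions: LiN(iPr)2 (2.2 equiv), THF, −78 °C; MeI, −78 °C
Reagents that add atoms: iodomethane, CI
Why: after the C7 alkoxide has formed, the amide base lithiates the vinylic C–H between the lactone carbonyl and the methoxy carbon (the only acidic position of a 5,5-disubstituted methyl tetronate) and the vinyllithium is C-methylated; the hindered alpha-hydrogen of the tert-butyl ester and the lithium alkoxide should not compete at −78 °C.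

Step 11
Reactants: 15 dimethyl methyl tetronate with silylalkyne
Product: 16 tert-butyl 7-ethynyl-7-hydroxy-2-methoxy-1-methyl-5-endo-[(2S)-3-methoxy-2,4-dimethyl-5-oxo-2,5-dihydrofuran-2-yl]bicyclo[2.2.1]hept-2-ene-6-exo-carboxylate
Conditions: Bu4NF, THF, 0 °C to rt
Reagents that add atoms: none
Why: fluoride cleaves the C(sp)–Si bond; ester, enol ether and methyl tetronate are stable to Bu4NF.

Step 12
Reactants: 16 7-ethynyl-7-hydroxynorbornene
Product: 18 tert-butyl 7-acetyl-7-hydroxy-2-methoxy-1-methyl-5-endo-[(2S)-3-methoxy-2,4-dimethyl-5-oxo-2,5-dihydrofuran-2-yl]bicyclo[2.2.1]hept-2-ene-6-exo-carboxylate, via spiro alkylidene carbonate 17 (not isolated)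
Conditions: AgOAc (10 mol %), DBU, CO2 (1 atm), MeCN, rt; then H2O, 40 °C
Reagents that add atoms: water, O; carbon dioxide, O=C=O (bound in 17; one equivalent is given back)
Why: carboxylative cyclisation of a tertiary propargylic alcohol (the alkoxide adds to CO2 and the carbonate oxygen closes 5-exo-dig on the silver-activated alkyne) and hydrolysis of the alkylidene carbonate give the methyl ketone with Markovnikov sense under basic conditions, so the acid-labile enol ether survives and no cation is formed at C7.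

Step 13
Reactants: 18 7-acetyl-7-hydroxynorbornene
Product: 19 tert-butyl 8-hydroxy-2-methoxy-1,8-dimethyl-5-[(2S)-3-methoxy-2,4-dimethyl-5-oxo-2,5-dihydrofuran-2-yl]-7-oxobicyclo[2.2.2]oct-2-ene-6-carboxylate
Conditions: Sc(OTf)3 (1.0 equiv), CH2Cl2, molecular sieves, 0 °C to rt
Reagents that add atoms: none
Why: Sc(OTf)3 binds the C7 hydroxyl and the acetyl oxygen in a five-membered chelate, which holds the O–C7–C(acyl)=O unit syn-periplanar and leaves both C7–bridgehead bonds about perpendicular to the carbonyl plane; the C7–C4 bond then migrates with its electron pair to the acetyl carbon while the former hydroxyl becomes the C7 ketone (alpha-ketol rearrangement). The closest known reaction type is the Lewis-acid-promoted ring-enlarging alpha-ketol shift of 1-acylcycloalkanols, the D-homoannulation of 17-hydroxy-20-oxo steroids being the classical case. The new six-membered ring C1–C7–C8–C4–C5–C6 is closed by this suprafacial 1,2-carbon shift (a one-carbon ring enlargement, not a cyclisation), which turns the one-carbon bridge into the C7–C8 bridge. C8 is the only new stereocentre and is set by the chelate: C4 adds to the one carbonyl face open to it in the syn-periplanar geometry, so the hydroxyl comes to lie over the C5–C6 bridge and the methyl over C2=C3, while C1, C4, C5, C6 and the tetronate carbon are not touched. The step needs C4 and not C1 to migrate, which is expected because migration of C1 would place the fully substituted C1 next to the new fully substituted carbinol carbon and because C4 is flanked by the electron-rich beta-carbon C3 of the enol ether. Release of norbornene strain makes the shift downhill, and a second (methyl) shift in the chelated, non-enolisable product should not occur at room temperature.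

Step 14
Reactants: 19 bicyclo[2.2.2]octene ketol enol ether
Product: 20 tert-butyl 8-hydroxy-1,8-dimethyl-5-[(2S)-3-methoxy-2,4-dimethyl-5-oxo-2,5-dihydrofuran-2-yl]-2,7-dioxobicyclo[2.2.2]octane-6-carboxylate
Conditions: 1 M HCl, THF, 0 °C to rt
Reagents that add atoms: water, O
Why: acid hydrolysis of the enol ether (protonation at C3, hemiketal, loss of methanol); C3 becomes CH2, no stereocentre is involved, and the tert-butyl ester and methyl tetronate tolerate dilute acid.

Step 15
Reactants: 20 C2/C7 diketone; 21 (E)-hex-4-enoic acid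
Product: 23 tert-butyl 3-[(E)-hex-4-enoyl]-2,8-dihydroxy-1,8-dimethyl-5-[(2S)-3-methoxy-2,4-dimethyl-5-oxo-2,5-dihydrofuran-2-yl]-7-oxobicyclo[2.2.2]oct-2-ene-6-carboxylate, via (E)-hex-4-enoyl chloride 22 (not isolated)
Conditions: 21, (COCl)2, DMF (cat.), CH2Cl2, 0 °C to rt, concentrate; then 20, MgBr2·OEt2, iPr2NEt, CH2Cl2, 0 °C to rt; 1 M HCl work-up
Reagents that add atoms: oxalyl chloride, O=C(Cl)C(=O)Cl (its chlorine is found only in 22)
Why: C-acylation of a ketone by soft enolisation (MgBr2·OEt2 and an amine base, then the acid chloride); C3 is the only enolisable position of 20 because C1 and both neighbours of the C7 ketone carry no hydrogen, and the product is held as its magnesium diketonate, which stops the reaction at mono-acylation.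

Step 16
Reactants: 23 beta-diketone tert-butyl ester
Product: 24 the corresponding C6 carboxylic acid
Conditions: CF3CO2H, CH2Cl2, 0 °C to rt
Reagents that add atoms: none
Why: acidolysis of the tert-butyl ester by loss of isobutene; the enolised diketone, the methyl tetronate and the isolated E alkene tolerate CF3CO2H at 0 °C.

Step 17
Reactants: 24 C6 carboxylic acid
Product: 25 the corresponding S-phenyl thioester
Conditions: PhSH, EDC·HCl, DMAP (cat.), CH2Cl2, 0 °C to rt
Reagents that add atoms: benzenethiol, Sc1ccccc1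
Why: carbodiimide coupling of the acid with thiophenol; the tertiary alcohol is too hindered to be acylated, and the C6 configuration (trans to C5) is the stable one.

Step 18
Reactants: 26 (E)-but-2-enal; 27 bis(4,4,5,5-tetramethyl-1,3,2-dioxaborolan-2-yl)methane
Product: 29 [(1E,3E)-penta-1,3-dien-1-yl]boronic acid, via dienyl pinacol boronate 28 (not isolated)
Conditions: 27, lithium 2,2,6,6-tetramethylpiperidide, THF, 0 °C; then 26, −78 °C to rt; then NaIO4, NH4OAc, acetone/H2O, rt
Reagents that add atoms: water, O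
Why: boron–Wittig olefination of the aldehyde with the lithiated geminal bis(boronate) gives the E alkenyl boronate by 1,2-addition and elimination of the B–O unit, and periodate cleavage of the pinacol ester frees the boronic acid.

Step 19
Reactants: 25 S-phenyl thioester; 29 [(1E,3E)-penta-1,3-dien-1-yl]boronic acid
Product: 30 O-methyl tetronate of the target (C6 sorbyl ketone)
Conditions: Pd2(dba)3 (2.5 mol %), P(2-furyl)3, copper thiophene-2-carboxylate Cu(O2CC4H3S) (1.6 equiv), THF, 50 °C
Reagents that add atoms: none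
Why: Liebeskind–Srogl coupling, in which zerovalent palladium inserts into the C(O)–S bond, the copper carboxylate takes up the thiolate and activates boron, and the dienyl group is transferred with retention of both E double bonds under neutral conditions that leave the ketones, the enol and the free alcohol alone.

Step 20
Reactants: 30 O-methyl tetronate of the target
Product: 31 target CNP0539719.2
Conditions: LiCl, DMSO, 50 °C; dilute HCl work-up
Reagents that add atoms: none
Why: SN2 attack of chloride on the O-methyl group of the vinylogous carbonate (methyl tetronate) releases the tetronic acid, and acid work-up gives the neutral target.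

**Compound list**

1 | (S)-4-[(tert-butyldimethylsilyl)oxy]cyclopent-2-en-1-one | O=C1C=C[C@@H](O[Si](C)(C)C(C)(C)C)C1 | starting material
2 | ethynyltri(propan-2-yl)silane | C#C[Si](C(C)C)(C(C)C)C(C)C | starting material
3 | (1R,4S)-4-[(tert-butyldimethylsilyl)oxy]-1-[(triisopropylsilyl)ethynyl]cyclopent-2-en-1-ol (OH cis to OTBS) | O[C@@]1(C#C[Si](C(C)C)(C(C)C)C(C)C)C=C[C@@H](O[Si](C)(C)C(C)(C)C)C1 | intermediate
4 | (1R,4S)-1-[(triisopropylsilyl)ethynyl]cyclopent-2-ene-1,4-diol | O[C@@]1(C#C[Si](C(C)C)(C(C)C)C(C)C)C=C[C@@H](O)C1 | intermediate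
5 | (R)-4-hydroxy-4-[(triisopropylsilyl)ethynyl]cyclopent-2-en-1-one | O=C1C=C[C@@](O)(C#C[Si](C(C)C)(C(C)C)C(C)C)C1 | intermediate
6 | (4S)-5-methyl-4-[(triisopropylsilyl)ethynyl]-4-[(trimethylsilyl)oxy]cyclopent-2-en-1-one, both C5 epimers | O=C1C=C[C@@](O[Si](C)(C)C)(C#C[Si](C(C)C)(C(C)C)C(C)C)C1C | intermediate
7 | (S)-{[3-methoxy-2-methyl-1-[(triisopropylsilyl)ethynyl]cyclopenta-2,4-dien-1-yl]oxy}trimethylsilane | COC1=C(C)[C@](O[Si](C)(C)C)(C#C[Si](C(C)C)(C(C)C)C(C)C)C=C1 | intermediate
8 | (S)-3-methoxy-2-methyl-1-[(triisopropylsilyl)ethynyl]cyclopenta-2,4-dien-1-ol | COC1=C(C)[C@](O)(C#C[Si](C(C)C)(C(C)C)C(C)C)C=C1 | intermediate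
9 | (E)-4-oxopent-2-enoic acid | CC(=O)/C=C/C(=O)O | starting material
10 | tert-butyl (E)-4-oxopent-2-enoate | CC(=O)/C=C/C(=O)OC(C)(C)C | intermediate
11 | tert-butyl 5-endo-acetyl-7-hydroxy-2-methoxy-1-methyl-7-[(triisopropylsilyl)ethynyl]bicyclo[2.2.1]hept-2-ene-6-exo-carboxylate (C7 OH over C5–C6, alkynyl over C2=C3) | CC(C)(C)OC(=O)[C@@H]1[C@@H](C(C)=O)[C@H]2C=C(OC)[C@]1(C)[C@]2(O)C#C[Si](C(C)C)(C(C)C)C(C)C | intermediate
12 | methyl propiolate | C#CC(=O)OC | starting material
13 | tert-butyl 7-hydroxy-5-endo-[(2S)-2-hydroxy-5-methoxy-5-oxopent-3-yn-2-yl]-2-methoxy-1-methyl-7-[(triisopropylsilyl)ethynyl]bicyclo[2.2.1]hept-2-ene-6-exo-carboxylate | CC(C)(C)OC(=O)[C@@H]1[C@@H]([C@](C)(O)C#CC(=O)OC)[C@H]2C=C(OC)[C@]1(C)[C@]2(O)C#C[Si](C(C)C)(C(C)C)C(C)C | intermediate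
14 | tert-butyl 7-hydroxy-2-methoxy-1-methyl-5-endo-[(2S)-3-methoxy-2-methyl-5-oxo-2,5-dihydrofuran-2-yl]-7-[(triisopropylsilyl)ethynyl]bicyclo[2.2.1]hept-2-ene-6-exo-carboxylate | CC(C)(C)OC(=O)[C@@H]1[C@@H]([C@]2(C)OC(=O)C=C2OC)[C@H]2C=C(OC)[C@]1(C)[C@]2(O)C#C[Si](C(C)C)(C(C)C)C(C)C | intermediate
15 | tert-butyl 7-hydroxy-2-methoxy-1-methyl-5-endo-[(2S)-3-methoxy-2,4-dimethyl-5-oxo-2,5-dihydrofuran-2-yl]-7-[(triisopropylsilyl)ethynyl]bicyclo[2.2.1]hept-2-ene-6-exo-carboxylate | CC(C)(C)OC(=O)[C@@H]1[C@@H]([C@]2(C)OC(=O)C(C)=C2OC)[C@H]2C=C(OC)[C@]1(C)[C@]2(O)C#C[Si](C(C)C)(C(C)C)C(C)C | intermediate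
16 | tert-butyl 7-ethynyl-7-hydroxy-2-methoxy-1-methyl-5-endo-[(2S)-3-methoxy-2,4-dimethyl-5-oxo-2,5-dihydrofuran-2-yl]bicyclo[2.2.1]hept-2-ene-6-exo-carboxylate | CC(C)(C)OC(=O)[C@@H]1[C@@H]([C@]2(C)OC(=O)C(C)=C2OC)[C@H]2C=C(OC)[C@]1(C)[C@]2(O)C#C | intermediate
17 | spiro carbonate of 16: C7 carries O–C(=O)–O–C(=CH2) as a 4-methylidene-1,3-dioxolan-2-one ring (carbonate oxygen on the C5–C6 side) | CC(C)(C)OC(=O)[C@@H]1[C@@H]([C@]2(C)OC(=O)C(C)=C2OC)[C@H]2C=C(OC)[C@]1(C)[C@]2(OC(=O)O3)C3=C | intermediate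
18 | tert-butyl 7-acetyl-7-hydroxy-2-methoxy-1-methyl-5-endo-[(2S)-3-methoxy-2,4-dimethyl-5-oxo-2,5-dihydrofuran-2-yl]bicyclo[2.2.1]hept-2-ene-6-exo-carboxylate (OH over C5–C6, acetyl over C2=C3) | CC(C)(C)OC(=O)[C@@H]1[C@@H]([C@]2(C)OC(=O)C(C)=C2OC)[C@H]2C=C(OC)[C@]1(C)[C@]2(O)C(C)=O | intermediate
19 | tert-butyl 8-hydroxy-2-methoxy-1,8-dimethyl-5-[(2S)-3-methoxy-2,4-dimethyl-5-oxo-2,5-dihydrofuran-2-yl]-7-oxobicyclo[2.2.2]oct-2-ene-6-carboxylate (C5 group syn to C2=C3, C6 ester syn to C7–C8, C8 OH toward C5–C6) | CC(C)(C)OC(=O)[C@@H]1[C@@H]([C@]2(C)OC(=O)C(C)=C2OC)[C@H]2C=C(OC)[C@]1(C)C(=O)[C@@]2(C)O | intermediate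
20 | tert-butyl 8-hydroxy-1,8-dimethyl-5-[(2S)-3-methoxy-2,4-dimethyl-5-oxo-2,5-dihydrofuran-2-yl]-2,7-dioxobicyclo[2.2.2]octane-6-carboxylate | CC(C)(C)OC(=O)[C@@H]1[C@@H]([C@]2(C)OC(=O)C(C)=C2OC)[C@H]2CC(=O)[C@]1(C)C(=O)[C@@]2(C)O | intermediate
21 | (E)-hex-4-enoic acid | C/C=C/CCC(=O)O | starting material
22 | (E)-hex-4-enoyl chloride | C/C=C/CCC(=O)Cl | intermediate
23 | tert-butyl 3-[(E)-hex-4-enoyl]-2,8-dihydroxy-1,8-dimethyl-5-[(2S)-3-methoxy-2,4-dimethyl-5-oxo-2,5-dihydrofuran-2-yl]-7-oxobicyclo[2.2.2]oct-2-ene-6-carboxylate | CC(C)(C)OC(=O)[C@@H]1[C@@H]([C@]2(C)OC(=O)C(C)=C2OC)[C@H]2C(C(=O)CC/C=C/C)=C(O)[C@]1(C)C(=O)[C@@]2(C)O | intermediate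
24 | 3-[(E)-hex-4-enoyl]-2,8-dihydroxy-1,8-dimethyl-5-[(2S)-3-methoxy-2,4-dimethyl-5-oxo-2,5-dihydrofuran-2-yl]-7-oxobicyclo[2.2.2]oct-2-ene-6-carboxylic acid | OC(=O)[C@@H]1[C@@H]([C@]2(C)OC(=O)C(C)=C2OC)[C@H]2C(C(=O)CC/C=C/C)=C(O)[C@]1(C)C(=O)[C@@]2(C)O | intermediate
25 | S-phenyl thioester of 24 | O=C(Sc1ccccc1)[C@@H]1[C@@H]([C@]2(C)OC(=O)C(C)=C2OC)[C@H]2C(C(=O)CC/C=C/C)=C(O)[C@]1(C)C(=O)[C@@]2(C)O | intermediate
26 | (E)-but-2-enal | C/C=C/C=O | starting material
27 | bis(4,4,5,5-tetramethyl-1,3,2-dioxaborolan-2-yl)methane | CC1(C)OB(CB2OC(C)(C)C(C)(C)O2)OC1(C)C | starting material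
28 | 4,4,5,5-tetramethyl-2-[(1E,3E)-penta-1,3-dien-1-yl]-1,3,2-dioxaborolane | C/C=C/C=C/B1OC(C)(C)C(C)(C)O1 | intermediate
29 | [(1E,3E)-penta-1,3-dien-1-yl]boronic acid | C/C=C/C=C/B(O)O | intermediate
30 | 6-[(2E,4E)-hexa-2,4-dienoyl]-3-[(E)-hex-4-enoyl]-2,8-dihydroxy-5-[(2S)-3-methoxy-2,4-dimethyl-5-oxo-2,5-dihydrofuran-2-yl]-1,8-dimethylbicyclo[2.2.2]oct-2-en-7-one | C/C=C/C=C/C(=O)[C@@H]1[C@@H]([C@]2(C)OC(=O)C(C)=C2OC)[C@H]2C(C(=O)CC/C=C/C)=C(O)[C@]1(C)C(=O)[C@@]2(C)O | intermediate
31 | CNP0539719.2: 6-[(2E,4E)-hexa-2,4-dienoyl]-3-[(E)-hex-4-enoyl]-2,8-dihydroxy-5-[(2S)-3-hydroxy-2,4-dimethyl-5-oxo-2,5-dihydrofuran-2-yl]-1,8-dimethylbicyclo[2.2.2]oct-2-en-7-one (C1 R, C4 S, C5 S, C6 R, C8 S in the numbering of the remark) | C/C=C/C=C/C(=O)[C@@H]1[C@@H]([C@]2(C)OC(=O)C(C)=C2O)[C@H]2C(C(=O)CC/C=C/C)=C(O)[C@]1(C)C(=O)[C@@]2(C)O | target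

**Step count and risks**

Total step count: 20. Longest linear sequence: 18 steps (steps 1–5, 7–17, 19 and 20).

The three steps most likely to fail:

1. Step 13 (ketol shift). What may go wrong: migration of the methyl-bearing bridgehead C1 in place of C4, loss of chelation control at C8, or a shift that stalls. Fallback: the bicyclo[2.2.2]octene is made directly by a cyclohexadienone Diels–Alder reaction. It sets out from dienophile 10 and returns at 19. 3-Methoxy-2,6-dimethylphenol F1 is dearomatised by enantioselective ortho-hydroxylation ([Cu(MeCN)4]PF6, the sparteine enantiomer that delivers the S product, O2; or a chiral aryl iodide with mCPBA) to (S)-6-hydroxy-3-methoxy-2,6-dimethylcyclohexa-2,4-dien-1-one F2, which is trapped in the same flask by 10. Addition syn to the quinol hydroxyl, with the acetyl carbon bonding to the CH terminus and the acetyl group endo, should give tert-butyl 5-acetyl-8-hydroxy-2-methoxy-1,8-dimethyl-7-oxobicyclo[2.2.2]oct-2-ene-6-carboxylate F3, which already holds the C7 ketone and the C8 carbinol. Lithium methyl propiolate should add to the acetyl group (the C7 ketone lies between two fully substituted carbons) to give the propargylic alcohol F4, NaOMe in MeOH closes the tetronate lacking the ring methyl group F5, and LiN(iPr)2/MeI gives 19.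

2. Step 7 (Diels–Alder reaction). What may go wrong: the ester takes the endo position in place of the acetyl group, or to a lesser degree the dienophile adds on the alkynyl face, so that the isomers are formed together. Fallback: the second acceptor is taken out of the dienophile. It sets out from diene 8 and returns at 11. (E)-5-[(tert-Butyldimethylsilyl)oxy]pent-3-en-2-one F6, whose only activating group is the acetyl, should follow the Alder endo rule and give the adduct with endo acetyl at C5 and exo CH2OTBS at C6 F7. HF·pyridine frees the primary alcohol F8 (the alkynyl silyl group stays), Dess–Martin periodinane buffered with NaHCO3 gives the aldehyde F9, NaClO2/NaH2PO4/2-methylbut-2-ene gives the acid F10, and tert-butyl 2,2,2-trichloroacetimidate gives 11.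

3. Step 8 (acetylide addition). What may go wrong: poor or reversed facial selectivity at the acetyl group, which would give the wrong configuration at the tetronate carbon. Fallback: the two carbon groups are put on the carbinol carbon in the opposite order, so that the same facial preference gives the wanted epimer. It sets out from diene 8 and returns at 13. tert-Butyl (E)-4-oxobut-2-enoate F11 (aldehyde as the controlling acceptor) gives the endo-formyl norbornene F12, lithium methyl propiolate gives the secondary propargylic alcohol F13 (both epimers), Dess–Martin periodinane gives the ynone F14, and 1,2-addition of MeCeCl2 (from MeLi and CeCl3, THF, −78 °C) gives 13.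

**Further compounds**

F1 | step 13 | 3-methoxy-2,6-dimethylphenol | COc1ccc(C)c(O)c1C
F2 | step 13 | (S)-6-hydroxy-3-methoxy-2,6-dimethylcyclohexa-2,4-dien-1-one | COC1=C(C)C(=O)[C@@](C)(O)C=C1
F3 | step 13 | tert-butyl 5-acetyl-8-hydroxy-2-methoxy-1,8-dimethyl-7-oxobicyclo[2.2.2]oct-2-ene-6-carboxylate | CC(C)(C)OC(=O)[C@@H]1[C@@H](C(C)=O)[C@H]2C=C(OC)[C@]1(C)C(=O)[C@@]2(C)O
F4 | step 13 | tert-butyl 8-hydroxy-5-[(2S)-2-hydroxy-5-methoxy-5-oxopent-3-yn-2-yl]-2-methoxy-1,8-dimethyl-7-oxobicyclo[2.2.2]oct-2-ene-6-carboxylate | CC(C)(C)OC(=O)[C@@H]1[C@@H]([C@](C)(O)C#CC(=O)OC)[C@H]2C=C(OC)[C@]1(C)C(=O)[C@@]2(C)O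
F5 | step 13 | tert-butyl 8-hydroxy-2-methoxy-1,8-dimethyl-5-[(2S)-3-methoxy-2-methyl-5-oxo-2,5-dihydrofuran-2-yl]-7-oxobicyclo[2.2.2]oct-2-ene-6-carboxylate | CC(C)(C)OC(=O)[C@@H]1[C@@H]([C@]2(C)OC(=O)C=C2OC)[C@H]2C=C(OC)[C@]1(C)C(=O)[C@@]2(C)O
F6 | step 7 | (E)-5-[(tert-butyldimethylsilyl)oxy]pent-3-en-2-one | CC(=O)/C=C/CO[Si](C)(C)C(C)(C)C
F7 | step 7 | 1-[6-exo-{[(tert-butyldimethylsilyl)oxy]methyl}-7-hydroxy-3-methoxy-4-methyl-7-[(triisopropylsilyl)ethynyl]bicyclo[2.2.1]hept-2-en-5-endo-yl]ethan-1-one (the acetyl-bearing carbon is C5 and the silyloxymethyl-bearing carbon is C6 in the numbering of the remark) | CC(C)(C)[Si](C)(C)OC[C@@H]1[C@@H](C(C)=O)[C@H]2C=C(OC)[C@]1(C)[C@]2(O)C#C[Si](C(C)C)(C(C)C)C(C)C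
F8 | step 7 | the primary alcohol from F7 (C6 exo CH2OH) | OC[C@@H]1[C@@H](C(C)=O)[C@H]2C=C(OC)[C@]1(C)[C@]2(O)C#C[Si](C(C)C)(C(C)C)C(C)C
F9 | step 7 | the aldehyde from F8 (C6 exo CHO) | O=C[C@@H]1[C@@H](C(C)=O)[C@H]2C=C(OC)[C@]1(C)[C@]2(O)C#C[Si](C(C)C)(C(C)C)C(C)C
F10 | step 7 | 5-endo-acetyl-7-hydroxy-2-methoxy-1-methyl-7-[(triisopropylsilyl)ethynyl]bicyclo[2.2.1]hept-2-ene-6-exo-carboxylic acid | OC(=O)[C@@H]1[C@@H](C(C)=O)[C@H]2C=C(OC)[C@]1(C)[C@]2(O)C#C[Si](C(C)C)(C(C)C)C(C)C
F11 | step 8 | tert-butyl (E)-4-oxobut-2-enoate | O=C/C=C/C(=O)OC(C)(C)C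
F12 | step 8 | tert-butyl 5-endo-formyl-7-hydroxy-2-methoxy-1-methyl-7-[(triisopropylsilyl)ethynyl]bicyclo[2.2.1]hept-2-ene-6-exo-carboxylate | CC(C)(C)OC(=O)[C@@H]1[C@@H](C=O)[C@H]2C=C(OC)[C@]1(C)[C@]2(O)C#C[Si](C(C)C)(C(C)C)C(C)C
F13 | step 8 | tert-butyl 7-hydroxy-5-endo-(1-hydroxy-4-methoxy-4-oxobut-2-yn-1-yl)-2-methoxy-1-methyl-7-[(triisopropylsilyl)ethynyl]bicyclo[2.2.1]hept-2-ene-6-exo-carboxylate, both carbinol epimers | CC(C)(C)OC(=O)[C@@H]1[C@@H](C(O)C#CC(=O)OC)[C@H]2C=C(OC)[C@]1(C)[C@]2(O)C#C[Si](C(C)C)(C(C)C)C(C)C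
F14 | step 8 | tert-butyl 7-hydroxy-2-methoxy-5-endo-(4-methoxy-4-oxobut-2-ynoyl)-1-methyl-7-[(triisopropylsilyl)ethynyl]bicyclo[2.2.1]hept-2-ene-6-exo-carboxylate | CC(C)(C)OC(=O)[C@@H]1[C@@H](C(=O)C#CC(=O)OC)[C@H]2C=C(OC)[C@]1(C)[C@]2(O)C#C[Si](C(C)C)(C(C)C)C(C)C
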